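**Retrosynthetic overview**
- Target acetate ⇐ acetylation of the erythro-(1S,2R) alcohol ⇐ dynamic-kinetic asymmetric hydrogenation of the racemic α-aryloxy ketone, which sets both stereocentres in one operation.
- α-Aryloxy ketone ⇐ C1–C2 bond: veratraldehyde as an acyl anion (Breslow intermediate) plus an aryl vinyl ether as latent oxocarbenium, in a carbene-catalysed Markovnikov hydroacylation.
- Aryl vinyl ether ⇐ O-vinylation of 4-allyl-2,6-dimethoxyphenol.
- Ring order: no ring is formed; both benzene rings come intact from the two commercial arenes.

Assumption: the SMILES descriptors are read as (1S,2R) on the propyl chain (erythro; 7S,8R in neolignan numbering), and a step is one operation ending in an isolation.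

**Step 1**
Reactants: 1 4-allyl-2,6-dimethoxyphenol
Product: 2 5-allyl-1,3-dimethoxy-2-(vinyloxy)benzene
Conditions: vinyl acetate (2 equiv), [Ir(cod)Cl]2 (1 mol%), Na2CO3 (0.6 equiv), toluene, 100 °C, Ar
Reagents that add atoms: vinyl acetate, C=COC(C)=O
Why: Iridium-catalysed transvinylation, in which the iridium aryloxide adds across the C=C of vinyl acetate and β-acetate elimination releases the aryl vinyl ether under carbonate-buffered conditions that spare the allyl group and the methyl ethers; no stereocentre is formed.

**Step 2**
Reactants: 2 5-allyl-1,3-dimethoxy-2-(vinyloxy)benzene; 3 3,4-dimethoxybenzaldehyde (veratraldehyde)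
Product: 5 rac-2-(4-allyl-2,6-dimethoxyphenoxy)-1-(3,4-dimethoxyphenyl)propan-1-one, via Breslow intermediate 4 (not isolated)
Conditions: 2 (1.0 equiv), 3 (2.0 equiv), 2-mesityl-6,7-dihydro-5H-pyrrolo[2,1-c][1,2,4]triazol-2-ium chloride (20 mol%), DBU (15 mol%), 4 Å MS, 1,4-dioxane, 100 °C, sealed tube, Ar
Reagents that add atoms: none
Why: Proposed new method: the triazolylidene carbene turns aldehyde 3 into the nucleophilic enaminol 4 (an acyl anion equivalent), and in a concerted, asynchronous ene-type step the O–H proton of 4 goes to the electron-rich CH2 terminus of vinyl ether 2 (helped by the residual azolium/DBU-H+ buffer, hence less base than azolium) while the carbinol carbon of 4 bonds to the O-bearing carbon as it gains oxocarbenium character, so two carbons that are both electrophilic in their parent forms are joined in Markovnikov fashion and collapse of the adduct returns the carbene and gives ketone 5 with every atom of 2 and 3 retained; the closest known reaction types are the carbene-catalysed hydroacylation of unactivated alkenes, cyclopropenes and styrenes and the addition of Breslow intermediates to iminium ions (aza-benzoin), the C2 stereocentre is deliberately formed racemic because it is base-labile and is set in step 3, and the isolated allyl C=C is not activated enough to compete.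

**Step 3**
Reactants: 5 rac-2-(4-allyl-2,6-dimethoxyphenoxy)-1-(3,4-dimethoxyphenyl)propan-1-one
Product: 7 (1S,2R)-2-(4-allyl-2,6-dimethoxyphenoxy)-1-(3,4-dimethoxyphenyl)propyl acetate, via erythro alcohol 6 (not isolated)
Conditions: (a) RuCl2[(S)-xylbinap][(S)-daipen] (1 mol%), t-BuOK (10 mol%), H2 (10 atm), i-PrOH, 25 °C; (b) vent, evaporate, then Ac2O (3 equiv), Et3N (4 equiv), DMAP (10 mol%), CH2Cl2, 0 °C to rt
Reagents that add atoms: acetic anhydride, CC(=O)OC(C)=O
Why: Noyori asymmetric hydrogenation with dynamic kinetic resolution followed by DMAP-catalysed acetylation: the alkoxide base epimerises C2 of 5 through its enolate faster than reduction, the (S)-xylbinap/(S)-daipen ruthenium hydride transfers H to the Re face of the aryl ketone (the sense that gives (R)-1-phenylethanol from acetophenone, here 1S), and the (2R)-ketone is expected to be the fast partner because in a Cram-chelate-like arrangement (carbonyl O and aryloxy O syn, bridged by K+ or the catalyst N–H, as in the cis-selective hydrogenation of 2-alkoxycyclohexanones and the erythro-selective hydride reductions of α-aryloxy propiophenones) the hydride passes the small α-H, giving erythro-(1S,2R)-6, which is acetylated in the same flask without touching either stereocentre or the allyl group (the catalyst does not reduce isolated C=C bonds).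

**Compound list**
1 | 4-allyl-2,6-dimethoxyphenol | C=CCc1cc(OC)c(O)c(OC)c1 | starting material
2 | 5-allyl-1,3-dimethoxy-2-(vinyloxy)benzene | C=CCc1cc(OC)c(OC=C)c(OC)c1 | intermediate
3 | 3,4-dimethoxybenzaldehyde (veratraldehyde) | COc1ccc(C=O)cc1OC | starting material
4 | Breslow intermediate: (3,4-dimethoxyphenyl)(hydroxy)methylidene adduct of 2-mesityl-6,7-dihydro-5H-pyrrolo[2,1-c][1,2,4]triazol-3-ylidene | OC(c1ccc(OC)c(OC)c1)=C1N(c2c(C)cc(C)cc2C)N=C2CCCN12 | intermediate (not isolated)
5 | rac-2-(4-allyl-2,6-dimethoxyphenoxy)-1-(3,4-dimethoxyphenyl)propan-1-one | C=CCc1cc(OC)c(OC(C)C(=O)c2ccc(OC)c(OC)c2)c(OC)c1 | intermediate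
6 | (1S,2R)-2-(4-allyl-2,6-dimethoxyphenoxy)-1-(3,4-dimethoxyphenyl)propan-1-ol (erythro) | C=CCc1cc(OC)c(O[C@H](C)[C@@H](O)c2ccc(OC)c(OC)c2)c(OC)c1 | intermediate (not isolated)
7 | (1S,2R)-2-(4-allyl-2,6-dimethoxyphenoxy)-1-(3,4-dimethoxyphenyl)propyl acetate | C=CCc1cc(OC)c(O[C@H](C)[C@@H](OC(C)=O)c2ccc(OC)c(OC)c2)c(OC)c1 | target

**Step count and risks**
Total step count: 3. Longest linear sequence: 3 (1 → 2 → 5 → 7; veratraldehyde 3 enters in step 2).

Steps most likely to fail, most risky first:

Step 2. The intermolecular hydroacylation is unprecedented for enol ethers; it may stop at the reversible benzoin of 3 or alkylate the carbene. The fallback sets out from compound 3 (using phenol 1 in place of vinyl ether 2) and comes back at compound 5. A thiazolylidene-catalysed cross-acyloin of 3 with excess acetaldehyde (3-benzyl-5-(2-hydroxyethyl)-4-methylthiazolium chloride, Cs2CO3, THF, rt) gives rac-2-hydroxy-1-(3,4-dimethoxyphenyl)propan-1-one F2. This is still an acyl anion C–C coupling, but onto an aldehyde. Mitsunobu etherification of F2 with phenol 1 (PPh3, DIAD, toluene, 0 °C to rt) then gives 5. Any racemisation is harmless because step 3 is dynamic.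

Step 3. The diastereosense of the dynamic resolution is predicted, not proven; the catalyst may pair with the (2S)-ketone and give the threo series. The fallback sets out from compound 5 and comes back at compound 7. Hydrogenation with the mirror-image catalyst RuCl2[(R)-xylbinap][(R)-daipen] (t-BuOK, H2, i-PrOH) gives (1R,2R)-2-(4-allyl-2,6-dimethoxyphenoxy)-1-(3,4-dimethoxyphenyl)propan-1-ol F3, which is isolated. A Mitsunobu reaction with acetic acid (AcOH, PPh3, DIAD, toluene, −20 °C to rt) then inverts C1 and installs the acetate in the same operation, giving 7. The risk here is partial loss of inversion at the electron-rich benzylic carbon.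

Step 1. The 2,6-disubstituted phenol may vinylate slowly, and iridium hydrides could move the allyl double bond into conjugation. The fallback sets out from compound 1 and comes back at compound 2. O-Alkylation with 1,2-dibromoethane (5 equiv, K2CO3, MeCN, reflux) gives 5-allyl-2-(2-bromoethoxy)-1,3-dimethoxybenzene F1. E2 elimination (t-BuOK, THF, 0 °C, short reaction time to keep the allyl group in place) then gives 2.

**Further compounds**
F1 | step 1 | 5-allyl-2-(2-bromoethoxy)-1,3-dimethoxybenzene | C=CCc1cc(OC)c(OCCBr)c(OC)c1
F2 | step 2 | rac-2-hydroxy-1-(3,4-dimethoxyphenyl)propan-1-one | CC(O)C(=O)c1ccc(OC)c(OC)c1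
F3 | step 3 | (1R,2R)-2-(4-allyl-2,6-dimethoxyphenoxy)-1-(3,4-dimethoxyphenyl)propan-1-ol | C=CCc1cc(OC)c(O[C@H](C)[C@H](O)c2ccc(OC)c(OC)c2)c(OC)c1
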